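## Retrosynthetic overview

1. Bicycle numbering used below: C-1 = oxygenated bridgehead, C-2 = CH carrying the arylmethyl group, C-3 = CMe2, C-4 = CH bridgehead, C-5 = quaternary carbon (methyl + chain), C-6 = CH2, C-7/C-8 = unsubstituted bridge. The last operations are O-sulfation of the one free phenol and desilylation. The four-carbon chain is cut in its middle: the lithium acetylide of a 5-ethynyl bicycle opens a spiro-oxetane on the oxepane-fused cyclohexane.
2. Key disconnection: the ArCH2–aryl bond, made by nickel-electrocatalytic decarboxylative coupling of the redox-active ester of the C-2 acetic acid with a silyl/benzyl-differentiated iodohydroquinone. The enabling feature is that the benzylic carbon is an exocyclic primary CH2 on C-2, which sits between the quaternary C-3 and the fully substituted bridgehead C-1. That position is neopentyl-like and closed to substitution chemistry, but as a primary radical it is unhindered, has no β-leaving group, and can reach the C-7=C-8 bridge only by disfavoured 4-exo or 5-endo closure.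
3. Bicyclo[2.2.2]octane: anionic double Michael addition of the α′-silyloxy dienolate of a 5-vinyl-4,4-dimethylcyclohexenone to methyl acrylate. The vinyl group is a masked CH2CO2H, set by rhodium-catalysed desymmetrisation of the dienone. The C-5 methyl comes from ester enolate alkylation, and the C-7 ketone is removed through its enol triflate.
4. Left half: 2-methylcyclohexenone is taken through CBS reduction, directed epoxidation and reductive alkylation of the epoxy ketone; the oxepane is closed by alkoxymercuration; the tertiary carbinol centre is set by methylenation, face-selective epoxidation and ring expansion to the oxetane.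
5. Ring order, right half: cyclohexenone ring (bought), then both remaining rings of the bicycle in one step, aromatic ring attached in the key step. Ring order, left half: cyclohexane (bought), oxepane, temporary oxetane (opened in the fragment union).

Key step: step 12

Remark: the target is taken as the free aryl hydrogen sulfate drawn in the SMILES; it would be released by an acidic ion-exchange work-up and is best stored as a salt. TBS = tert-butyldimethylsilyl, TIPS = triisopropylsilyl.

## Route

Step 1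
Reactants: 1 4-(benzyloxy)phenol
Product: 2 4-(benzyloxy)-2-iodophenol
Conditions: N-iodosuccinimide (1.0 equiv), p-TsOH (cat.), MeCN, 0 °C → rt
Reagents that add atoms: N-iodosuccinimide, O=C1CCC(=O)N1I
Why: Electrophilic aromatic iodination; the free hydroxyl is the stronger ortho/para director and its para position is blocked, so iodine should enter ortho to OH, next to the oxygen that stays free in the target.

Step 2
Reactants: 2 4-(benzyloxy)-2-iodophenol
Product: 3 [4-(benzyloxy)-2-iodophenoxy]triisopropylsilane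
Conditions: i-Pr3SiCl, imidazole, DMF, rt
Reagents that add atoms: triisopropylsilyl chloride, CC(C)[Si](Cl)(C(C)C)C(C)C
Why: Silyl ether formation; the bulky TIPS group masks the phenol that must not be sulfated and should withstand bases, hydrides and hydrogenolysis until the last step.

Step 3
Reactants: 4 4,4-dimethylcyclohexa-2,5-dien-1-one
Product: 5 (S)-4,4-dimethyl-5-vinylcyclohex-2-en-1-one
Conditions: potassium vinyltrifluoroborate, [Rh(cod)2]BF4 (3 mol%), (S)-BINAP (3.3 mol%), toluene/H2O (10:1), 80 °C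
Reagents that add atoms: potassium vinyltrifluoroborate, C=C[B-](F)(F)F.[K+]
Why: Rhodium-catalysed asymmetric 1,4-addition of an alkenylboron reagent (Hayashi–Miyaura reaction) desymmetrises the prochiral dienone; the (S)-BINAP–rhodium complex should deliver the vinyl group to the same enone face as in the cyclohex-2-enone case, setting C-5 as S.

Step 4
Reactants: 5 (S)-4,4-dimethyl-5-vinylcyclohex-2-en-1-one
Product: 7 (5S,6R)-6-hydroxy-4,4-dimethyl-5-vinylcyclohex-2-en-1-one, via sodium dienolate 6 (not isolated)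
Conditions: NaN(SiMe3)2, THF, −78 °C; then 2-(phenylsulfonyl)-3-phenyloxaziridine, −78 °C; H2O
Reagents that add atoms: 2-(phenylsulfonyl)-3-phenyloxaziridine, O=S(=O)(N1OC1c1ccccc1)c1ccccc1
Why: Deprotonation can occur only at C-6 (C-4 is quaternary) and the enolate is oxidised by the N-sulfonyloxaziridine (Davis enolate hydroxylation) anti to the neighbouring vinyl group; this carbinol stereocentre is erased again in step 6.

Step 5
Reactants: 7 (5S,6R)-6-hydroxy-4,4-dimethyl-5-vinylcyclohex-2-en-1-one
Product: 8 (5S,6R)-6-[(tert-butyldimethylsilyl)oxy]-4,4-dimethyl-5-vinylcyclohex-2-en-1-one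
Conditions: t-BuMe2SiOTf, 2,6-lutidine, CH2Cl2, −78 → 0 °C
Reagents that add atoms: tert-butyldimethylsilyl triflate, CC(C)(C)[Si](C)(C)OS(=O)(=O)C(F)(F)F
Why: Silyl ether formation with the silyl triflate; a silyl ether is chosen for the future bridgehead oxygen because it offers no weak C–H bond within reach of the radical generated in step 12.

Step 6
Reactants: 8 (5S,6R)-6-[(tert-butyldimethylsilyl)oxy]-4,4-dimethyl-5-vinylcyclohex-2-en-1-one; 9 methyl acrylate
Product: 12 methyl 1-[(tert-butyldimethylsilyl)oxy]-3,3-dimethyl-7-oxo-2-vinylbicyclo[2.2.2]octane-5-carboxylate (2-vinyl anti to the C-5/C-6 bridge; ester syn to the C-7/C-8 bridge), via lithium dienolate 10 (not isolated), via lithium ester enolate 11 (not isolated)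
Conditions: LiN(i-Pr)2, THF, −78 °C; then methyl acrylate, −78 °C → rt; H2O
Reagents that add atoms: none
Why: Anionic double Michael addition (formal [4+2] of the 2-oxido diene): the enolate carbon adds to the acrylate anti to the pseudo-axial vinyl group on the adjacent carbon and the ester enolate then closes onto the enone β-carbon on the same face, so both bridgeheads are fixed relative to C-2 with the vinyl group anti to the new bridge, while the ester configuration is irrelevant because C-5 is planarised in step 9.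

Step 7
Reactants: 12 methyl 1-[(tert-butyldimethylsilyl)oxy]-3,3-dimethyl-7-oxo-2-vinylbicyclo[2.2.2]octane-5-carboxylate
Product: 14 methyl 1-[(tert-butyldimethylsilyl)oxy]-3,3-dimethyl-7-[(trifluoromethylsulfonyl)oxy]-2-vinylbicyclo[2.2.2]oct-7-ene-5-carboxylate, via potassium enolate 13 (not isolated)
Conditions: KN(SiMe3)2, THF, −78 °C; then PhNTf2
Reagents that add atoms: N-phenylbis(trifluoromethanesulfonimide), O=S(=O)(N(c1ccccc1)S(=O)(=O)C(F)(F)F)C(F)(F)F
Why: Enol triflate formation; the ketone can enolise only towards C-8 (C-1 is a quaternary bridgehead) and is more acidic than the ester, so its potassium enolate should be trapped on oxygen.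

Step 8
Reactants: 14 methyl 1-[(tert-butyldimethylsilyl)oxy]-3,3-dimethyl-7-[(trifluoromethylsulfonyl)oxy]-2-vinylbicyclo[2.2.2]oct-7-ene-5-carboxylate
Product: 15 methyl 1-[(tert-butyldimethylsilyl)oxy]-3,3-dimethyl-2-vinylbicyclo[2.2.2]oct-7-ene-5-carboxylate
Conditions: Pd(OAc)2 (5 mol%), PPh3 (10 mol%), HCO2H, n-Bu3N, DMF, 60 °C
Reagents that add atoms: none
Why: Palladium-catalysed formate reduction of an enol triflate (oxidative addition to zerovalent palladium, formate decarboxylation, C–H reductive elimination) removes the ketone oxygen and leaves the C-7=C-8 alkene, which is hydrogenated in step 26.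

Step 9
Reactants: 15 methyl 1-[(tert-butyldimethylsilyl)oxy]-3,3-dimethyl-2-vinylbicyclo[2.2.2]oct-7-ene-5-carboxylate
Product: 17 methyl 1-[(tert-butyldimethylsilyl)oxy]-3,3,5-trimethyl-2-vinylbicyclo[2.2.2]oct-7-ene-5-carboxylate (5-methyl and 2-vinyl syn to the C-7=C-8 bridge), via lithium ester enolate 16 (not isolated)
Conditions: LiN(i-Pr)2, THF/DMPU, −78 °C; then MeI, −78 → 0 °C
Reagents that add atoms: iodomethane, CI
Why: Ester enolate alkylation; iodomethane should approach the exocyclic enolate at C-5 from the face turned to the flat C-7=C-8 bridge because the other face is blocked by the C-3 methyl group that points at C-5, which sets the quaternary centre with the ester carbon (future chain) syn to C-3.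

Step 10
Reactants: 17 methyl 1-[(tert-butyldimethylsilyl)oxy]-3,3,5-trimethyl-2-vinylbicyclo[2.2.2]oct-7-ene-5-carboxylate
Product: 19 methyl 1-[(tert-butyldimethylsilyl)oxy]-2-(2-hydroxyethyl)-3,3,5-trimethylbicyclo[2.2.2]oct-7-ene-5-carboxylate, via B-alkyl-9-BBN adduct 18 (not isolated)
Conditions: 9-BBN, THF, 0 °C → rt; then NaOH, H2O2, 0 °C
Reagents that add atoms: hydrogen peroxide, OO
Why: Anti-Markovnikov hydroboration–oxidation; 9-BBN should select the monosubstituted vinyl group over the hindered cis-disubstituted bicyclic alkene, and alkaline peroxide replaces boron by OH.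

Step 11
Reactants: 19 methyl 1-[(tert-butyldimethylsilyl)oxy]-2-(2-hydroxyethyl)-3,3,5-trimethylbicyclo[2.2.2]oct-7-ene-5-carboxylate
Product: 21 2-{1-[(tert-butyldimethylsilyl)oxy]-5-(methoxycarbonyl)-3,3,5-trimethylbicyclo[2.2.2]oct-7-en-2-yl}acetic acid, via aldehyde 20 (not isolated)
Conditions: TEMPO (20 mol%), PhI(OAc)2 (2.5 equiv), MeCN/H2O (1:1), rt
Reagents that add atoms: water, O
Why: Nitroxyl-catalysed oxidation takes the primary alcohol through the aldehyde hydrate to the acid without touching the alkene, the ester or the silyl ether.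

Step 12
Reactants: 21 2-{1-[(tert-butyldimethylsilyl)oxy]-5-(methoxycarbonyl)-3,3,5-trimethylbicyclo[2.2.2]oct-7-en-2-yl}acetic acid; 3 [4-(benzyloxy)-2-iodophenoxy]triisopropylsilane
Product: 23 methyl 2-[5-(benzyloxy)-2-(triisopropylsilyloxy)benzyl]-1-[(tert-butyldimethylsilyl)oxy]-3,3,5-trimethylbicyclo[2.2.2]oct-7-ene-5-carboxylate, via N-acyloxyphthalimide ester 22 (not isolated)
Conditions: N-hydroxyphthalimide, i-PrN=C=N-i-Pr, DMAP (cat.), CH2Cl2, rt; then 3 (1.5 equiv), NiCl2·6H2O (20 mol%), 4,4′-di-tert-butyl-2,2′-bipyridine (20 mol%), LiBr, DMA, Mg anode/RVC cathode, constant current, rt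
Reagents that add atoms: none
Why: This is a nickel-electrocatalytic decarboxylative C(sp3)–C(sp2) coupling of a redox-active ester with an aryl iodide, the closest known reaction type being the electroreductive nickel-catalysed arylation of N-acyloxyphthalimides, run here after in-flask carbodiimide esterification of 21. Cathodically generated low-valent nickel inserts into the C–I bond of 3 and transfers an electron to 22, which loses phthalimide anion and CO2 to give the primary radical at the future benzylic carbon; capture of this radical by the arylnickel species and reductive elimination from trivalent nickel should forge the CH2–aryl bond, the magnesium anode supplying the electrons. The step closes no ring and creates no stereocentre, and the adjacent stereocentre C-2 is untouched because the radical sits one carbon away. It needs cross-coupling to win over hydrodecarboxylation, dimerisation and intramolecular hydrogen abstraction, and the substrate secures this: the radical is primary and unhindered although its carbon is neopentyl-like (C-2 between quaternary C-3 and bridgehead C-1), the bridgehead oxygen is a silyl ether (no γ-lactonisation of the active ester, no weak C–H bond in a 1,5-relationship), and the C-7=C-8 bond could be reached only by disfavoured 4-exo or 5-endo closure. The ester, both silyl ethers and the benzyl ether should be inert to the mild reductive conditions, so the arene arrives with its two oxygens already differentiated for the late sulfation.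

Step 13
Reactants: 23 methyl 2-[5-(benzyloxy)-2-(triisopropylsilyloxy)benzyl]-1-[(tert-butyldimethylsilyl)oxy]-3,3,5-trimethylbicyclo[2.2.2]oct-7-ene-5-carboxylate
Product: 24 {2-[5-(benzyloxy)-2-(triisopropylsilyloxy)benzyl]-1-[(tert-butyldimethylsilyl)oxy]-3,3,5-trimethylbicyclo[2.2.2]oct-7-en-5-yl}methanol
Conditions: i-Bu2AlH (3 equiv), CH2Cl2, −78 → 0 °C; Rochelle salt
Reagents that add atoms: none
Why: Hydride reduction of the hindered ester to the primary alcohol; silyl and benzyl ethers are inert.

Step 14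
Reactants: 24 {2-[5-(benzyloxy)-2-(triisopropylsilyloxy)benzyl]-1-[(tert-butyldimethylsilyl)oxy]-3,3,5-trimethylbicyclo[2.2.2]oct-7-en-5-yl}methanol
Product: 25 2-[5-(benzyloxy)-2-(triisopropylsilyloxy)benzyl]-1-[(tert-butyldimethylsilyl)oxy]-3,3,5-trimethylbicyclo[2.2.2]oct-7-ene-5-carbaldehyde
Conditions: Dess–Martin periodinane, NaHCO3, CH2Cl2, rt
Reagents that add atoms: none
Why: Dess–Martin oxidation of the neopentyl alcohol to the non-enolisable aldehyde.

Step 15
Reactants: 25 2-[5-(benzyloxy)-2-(triisopropylsilyloxy)benzyl]-1-[(tert-butyldimethylsilyl)oxy]-3,3,5-trimethylbicyclo[2.2.2]oct-7-ene-5-carbaldehyde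
Product: 26 {4-(benzyloxy)-2-[(1-[(tert-butyldimethylsilyl)oxy]-5-ethynyl-3,3,5-trimethylbicyclo[2.2.2]oct-7-en-2-yl)methyl]phenoxy}triisopropylsilane
Conditions: dimethyl (1-diazo-2-oxopropyl)phosphonate, K2CO3, MeOH, 0 °C → rt
Reagents that add atoms: dimethyl (1-diazo-2-oxopropyl)phosphonate, COP(=O)(OC)C(=[N+]=[N-])C(C)=O
Why: Seyferth–Gilbert homologation in the Ohira–Bestmann variant; the diazomethylphosphonate anion formed in the flask olefinates the aldehyde and the diazoalkene loses N2 with a 1,2-hydrogen shift, and the quaternary α-carbon cannot epimerise.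

Step 16
Reactants: 27 2-methylcyclohex-2-en-1-one
Product: 28 (R)-2-methylcyclohex-2-en-1-ol
Conditions: (S)-Me-CBS (10 mol%), BH3·SMe2, THF, −20 °C
Reagents that add atoms: none
Why: Corey–Bakshi–Shibata reduction; with the trisubstituted alkene side as the large group, the (S)-oxazaborolidine should deliver hydride to give the (R)-allylic alcohol.

Step 17
Reactants: 28 (R)-2-methylcyclohex-2-en-1-ol
Product: 29 (1R,2R,6S)-1-methyl-7-oxabicyclo[4.1.0]heptan-2-ol (epoxide cis to the hydroxyl)
Conditions: VO(acac)2 (2 mol%), t-BuOOH, CH2Cl2, 0 °C → rt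
Reagents that add atoms: tert-butyl hydroperoxide, CC(C)(C)OO
Why: Hydroxyl-directed vanadium-catalysed epoxidation of a cyclic allylic alcohol places the oxygen cis to the hydroxyl, so the carbinol centre relays its configuration to both epoxide carbons.

Step 18
Reactants: 29 (1R,2R,6S)-1-methyl-7-oxabicyclo[4.1.0]heptan-2-ol
Product: 30 (1S,6S)-1-methyl-7-oxabicyclo[4.1.0]heptan-2-one
Conditions: Dess–Martin periodinane, NaHCO3, CH2Cl2, 0 °C → rt
Reagents that add atoms: none
Why: Dess–Martin oxidation of the secondary alcohol to the α,β-epoxy ketone under buffered conditions that leave the epoxide intact.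

Step 19
Reactants: 30 (1S,6S)-1-methyl-7-oxabicyclo[4.1.0]heptan-2-one; 31 5-iodo-2-methylpent-2-ene
Product: 33 (2R,3S)-3-hydroxy-2-methyl-2-(4-methylpent-3-en-1-yl)cyclohexan-1-one, via dilithium enolate alkoxide 32 (not isolated)
Conditions: Li (2.1 equiv), NH3(l)/THF, −78 °C; then 31, −78 → −33 °C; H2O
Reagents that add atoms: none
Why: Dissolving-metal cleavage of the Cα–O bond of an α,β-epoxy ketone gives the regiodefined enolate bearing a β-lithium alkoxide, and its alkylation (reductive alkylation) should occur anti to that pseudo-axial alkoxide, which sets the quaternary carbon with the pentenyl chain trans to the hydroxyl.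

Step 20
Reactants: 33 (2R,3S)-3-hydroxy-2-methyl-2-(4-methylpent-3-en-1-yl)cyclohexan-1-one
Product: 35 (5aR,9aS)-2,2,5a-trimethyloctahydro-1-benzoxepin-6(2H)-one, via organomercurial 34 (not isolated)
Conditions: Hg(OCOCF3)2, MeCN, −20 °C; then n-Bu3SnH, AIBN (cat.), THF, rt
Reagents that add atoms: none
Why: Intramolecular alkoxymercuration–demercuration; the equatorial hydroxyl attacks the mercurinium ion at its tertiary carbon (Markovnikov, 7-endo) to close the trans-fused 2,2-dimethyloxepane, and tin hydride removes mercury by a radical chain without reducing the ketone.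

Step 21
Reactants: 35 (5aR,9aS)-2,2,5a-trimethyloctahydro-1-benzoxepin-6(2H)-one
Product: 37 (5aR,7S,9aS)-2,2,5a,7-tetramethyloctahydro-1-benzoxepin-6(2H)-one, via lithium enolate 36 (not isolated)
Conditions: LiN(i-Pr)2, THF, −78 °C; then MeI; then NaOMe (cat.), MeOH, rt
Reagents that add atoms: iodomethane, CI
Why: Enolate methylation at the only enolisable position (C-7) followed by base equilibration, which should leave the methyl group equatorial (trans to the axial angular methyl) in the conformationally locked trans-fused system.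

Step 22
Reactants: 37 (5aR,7S,9aS)-2,2,5a,7-tetramethyloctahydro-1-benzoxepin-6(2H)-one
Product: 38 2,2,5a,7-tetramethyl-6-methylidenedecahydro-1-benzoxepine (configuration as in 37)
Conditions: Ph3PCH3Br, KOt-Bu, toluene, 90 °C
Reagents that add atoms: methyltriphenylphosphonium bromide, C[P+](c1ccccc1)(c1ccccc1)c1ccccc1.[Br-]
Why: Wittig methylenation of the hindered ketone under forcing conditions; any epimerisation at C-7 only restores the equatorial methyl.

Step 23
Reactants: 38 2,2,5a,7-tetramethyl-6-methylidenedecahydro-1-benzoxepine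
Product: 39 2,2,5a,7-tetramethyloctahydro-2H-spiro[1-benzoxepine-6,2′-oxirane] (oxirane oxygen axial; anti to the 5a-methyl)
Conditions: m-CPBA, NaHCO3, CH2Cl2, 0 °C
Reagents that add atoms: 3-chloroperbenzoic acid, OOC(=O)c1cccc(Cl)c1
Why: Peracid (Prilezhaev) epoxidation of the exocyclic alkene from the face anti to the adjacent axial angular methyl group puts the oxygen axial and the CH2 equatorial, which sets the tertiary carbinol centre.

Step 24
Reactants: 39 2,2,5a,7-tetramethyloctahydro-2H-spiro[1-benzoxepine-6,2′-oxirane]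
Product: 40 2,2,5a,7-tetramethyloctahydro-2H-spiro[1-benzoxepine-6,2′-oxetane] (oxetane oxygen on C-6; axial)
Conditions: Me3S(O)I, KOt-Bu, t-BuOH, 60 °C
Reagents that add atoms: trimethylsulfoxonium iodide, C[S+](C)(C)=O.[I-]
Why: Ring expansion of an epoxide with dimethylsulfoxonium methylide (Corey–Chaykovsky-type homologation); the ylide opens the oxirane at its CH2 and the tertiary alkoxide displaces dimethyl sulfoxide 4-exo-tet, so the C–O bond of the stereocentre is never broken.

Step 25
Reactants: 26 {4-(benzyloxy)-2-[(1-[(tert-butyldimethylsilyl)oxy]-5-ethynyl-3,3,5-trimethylbicyclo[2.2.2]oct-7-en-2-yl)methyl]phenoxy}triisopropylsilane; 40 2,2,5a,7-tetramethyloctahydro-2H-spiro[1-benzoxepine-6,2′-oxetane]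
Product: 42 6-(4-{2-[5-(benzyloxy)-2-(triisopropylsilyloxy)benzyl]-1-[(tert-butyldimethylsilyl)oxy]-3,3,5-trimethylbicyclo[2.2.2]oct-7-en-5-yl}but-3-yn-1-yl)-2,2,5a,7-tetramethyldecahydro-1-benzoxepin-6-ol, via lithium acetylide 41 (not isolated)
Conditions: n-BuLi, THF, −78 °C; then BF3·OEt2; then 40, −78 °C
Reagents that add atoms: none
Why: Boron trifluoride-promoted SN2 opening of an oxetane by a lithium acetylide at the unhindered CH2–O carbon joins the halves and liberates the tertiary alcohol with its configuration intact.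

Step 26
Reactants: 42 the alkynol from step 25
Product: 43 6-(4-{2-[5-hydroxy-2-(triisopropylsilyloxy)benzyl]-1-[(tert-butyldimethylsilyl)oxy]-3,3,5-trimethylbicyclo[2.2.2]octan-5-yl}butyl)-2,2,5a,7-tetramethyldecahydro-1-benzoxepin-6-ol
Conditions: H2 (3 atm), Pd(OH)2/C, EtOAc/EtOH, rt
Reagents that add atoms: none
Why: Heterogeneous catalytic hydrogenation saturates the alkyne and the bicyclic alkene and hydrogenolyses the aryl benzyl ether while both silyl ethers survive; no stereocentre is formed or touched.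

Step 27
Reactants: 43 the phenol from step 26
Product: 44 3-({1-[(tert-butyldimethylsilyl)oxy]-5-[4-(6-hydroxy-2,2,5a,7-tetramethyldecahydro-1-benzoxepin-6-yl)butyl]-3,3,5-trimethylbicyclo[2.2.2]octan-2-yl}methyl)-4-(triisopropylsilyloxy)phenyl hydrogen sulfate
Conditions: SO3·pyridine (1.5 equiv), pyridine, rt; H+ ion-exchange work-up
Reagents that add atoms: sulfur trioxide–pyridine complex, O=S(=O)([O-])[n+]1ccccc1
Why: O-Sulfation with the sulfur trioxide–pyridine complex; the free phenol should react much faster than the hindered tertiary alcohol and the other phenolic oxygen is still silylated, so the sulfate is placed unambiguously.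

Step 28
Reactants: 44 the silylated aryl hydrogen sulfate from step 27
Product: 45 CNP0255133.1 (target)
Conditions: HF·pyridine, pyridine/THF, 0 °C → rt
Reagents that add atoms: none
Why: Fluoride-mediated desilylation (strong Si–F bond) cleaves the aryl TIPS ether and the tertiary bridgehead TBS ether under buffered conditions that an aryl sulfate monoester should tolerate.

## Compound list

1 | 4-(benzyloxy)phenol | Oc1ccc(OCc2ccccc2)cc1 | starting material
2 | 4-(benzyloxy)-2-iodophenol | Oc1ccc(OCc2ccccc2)cc1I | intermediate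
3 | [4-(benzyloxy)-2-iodophenoxy]triisopropylsilane | CC(C)[Si](Oc1ccc(OCc2ccccc2)cc1I)(C(C)C)C(C)C | intermediate
4 | 4,4-dimethylcyclohexa-2,5-dien-1-one | CC1(C)C=CC(=O)C=C1 | starting material
5 | (S)-4,4-dimethyl-5-vinylcyclohex-2-en-1-one | C=C[C@@H]1CC(=O)C=CC1(C)C | intermediate
6 | sodium dienolate of 5 | [Na+].[O-]C1=C[C@@H](C=C)C(C)(C)C=C1 | intermediate
7 | (5S,6R)-6-hydroxy-4,4-dimethyl-5-vinylcyclohex-2-en-1-one | C=C[C@@H]1[C@@H](O)C(=O)C=CC1(C)C | intermediate
8 | (5S,6R)-6-[(tert-butyldimethylsilyl)oxy]-4,4-dimethyl-5-vinylcyclohex-2-en-1-one | C=C[C@@H]1[C@@H](O[Si](C)(C)C(C)(C)C)C(=O)C=CC1(C)C | intermediate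
9 | methyl acrylate | C=CC(=O)OC | starting material
10 | lithium dienolate of 8 | [Li+].[O-]C1=C(O[Si](C)(C)C(C)(C)C)[C@@H](C=C)C(C)(C)C=C1 | intermediate
11 | lithium ester enolate of the first Michael adduct | [Li+].COC([O-])=CC[C@@]1(O[Si](C)(C)C(C)(C)C)C(=O)C=CC(C)(C)[C@@H]1C=C | intermediate
12 | methyl 1-[(tert-butyldimethylsilyl)oxy]-3,3-dimethyl-7-oxo-2-vinylbicyclo[2.2.2]octane-5-carboxylate (vinyl anti to the C-5/C-6 bridge, ester syn to the C-7/C-8 bridge) | COC(=O)[C@H]1C[C@@]2(O[Si](C)(C)C(C)(C)C)C(=O)C[C@@H]1C(C)(C)[C@@H]2C=C | intermediate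
13 | potassium enolate of 12 | [K+].COC(=O)[C@H]1C[C@@]2(O[Si](C)(C)C(C)(C)C)C([O-])=C[C@@H]1C(C)(C)[C@@H]2C=C | intermediate
14 | methyl 1-[(tert-butyldimethylsilyl)oxy]-3,3-dimethyl-7-[(trifluoromethylsulfonyl)oxy]-2-vinylbicyclo[2.2.2]oct-7-ene-5-carboxylate | COC(=O)[C@H]1C[C@@]2(O[Si](C)(C)C(C)(C)C)C(OS(=O)(=O)C(F)(F)F)=C[C@@H]1C(C)(C)[C@@H]2C=C | intermediate
15 | methyl 1-[(tert-butyldimethylsilyl)oxy]-3,3-dimethyl-2-vinylbicyclo[2.2.2]oct-7-ene-5-carboxylate | COC(=O)[C@H]1C[C@@]2(O[Si](C)(C)C(C)(C)C)C=C[C@@H]1C(C)(C)[C@@H]2C=C | intermediate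
16 | lithium ester enolate of 15 | [Li+].COC([O-])=C1C[C@@]2(O[Si](C)(C)C(C)(C)C)C=C[C@@H]1C(C)(C)[C@@H]2C=C | intermediate
17 | methyl 1-[(tert-butyldimethylsilyl)oxy]-3,3,5-trimethyl-2-vinylbicyclo[2.2.2]oct-7-ene-5-carboxylate (5-methyl and 2-vinyl syn to the C-7=C-8 bridge) | COC(=O)[C@]1(C)C[C@@]2(O[Si](C)(C)C(C)(C)C)C=C[C@@H]1C(C)(C)[C@@H]2C=C | intermediate
18 | B-alkyl-9-borabicyclo[3.3.1]nonane adduct of 17 | COC(=O)[C@]1(C)C[C@@]2(O[Si](C)(C)C(C)(C)C)C=C[C@@H]1C(C)(C)[C@@H]2CCB1C3CCCC1CCC3 | intermediate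
19 | methyl 1-[(tert-butyldimethylsilyl)oxy]-2-(2-hydroxyethyl)-3,3,5-trimethylbicyclo[2.2.2]oct-7-ene-5-carboxylate | COC(=O)[C@]1(C)C[C@@]2(O[Si](C)(C)C(C)(C)C)C=C[C@@H]1C(C)(C)[C@@H]2CCO | intermediate
20 | methyl 1-[(tert-butyldimethylsilyl)oxy]-3,3,5-trimethyl-2-(2-oxoethyl)bicyclo[2.2.2]oct-7-ene-5-carboxylate | COC(=O)[C@]1(C)C[C@@]2(O[Si](C)(C)C(C)(C)C)C=C[C@@H]1C(C)(C)[C@@H]2CC=O | intermediate
21 | 2-{1-[(tert-butyldimethylsilyl)oxy]-5-(methoxycarbonyl)-3,3,5-trimethylbicyclo[2.2.2]oct-7-en-2-yl}acetic acid | COC(=O)[C@]1(C)C[C@@]2(O[Si](C)(C)C(C)(C)C)C=C[C@@H]1C(C)(C)[C@@H]2CC(=O)O | intermediate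
22 | N-acyloxyphthalimide (redox-active) ester of 21 | COC(=O)[C@]1(C)C[C@@]2(O[Si](C)(C)C(C)(C)C)C=C[C@@H]1C(C)(C)[C@@H]2CC(=O)ON1C(=O)c3ccccc3C1=O | intermediate
23 | methyl 2-[5-(benzyloxy)-2-(triisopropylsilyloxy)benzyl]-1-[(tert-butyldimethylsilyl)oxy]-3,3,5-trimethylbicyclo[2.2.2]oct-7-ene-5-carboxylate | COC(=O)[C@]1(C)C[C@@]2(O[Si](C)(C)C(C)(C)C)C=C[C@@H]1C(C)(C)[C@@H]2Cc1cc(OCc3ccccc3)ccc1O[Si](C(C)C)(C(C)C)C(C)C | intermediate
24 | {2-[5-(benzyloxy)-2-(triisopropylsilyloxy)benzyl]-1-[(tert-butyldimethylsilyl)oxy]-3,3,5-trimethylbicyclo[2.2.2]oct-7-en-5-yl}methanol | OC[C@]1(C)C[C@@]2(O[Si](C)(C)C(C)(C)C)C=C[C@@H]1C(C)(C)[C@@H]2Cc1cc(OCc3ccccc3)ccc1O[Si](C(C)C)(C(C)C)C(C)C | intermediate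
25 | 2-[5-(benzyloxy)-2-(triisopropylsilyloxy)benzyl]-1-[(tert-butyldimethylsilyl)oxy]-3,3,5-trimethylbicyclo[2.2.2]oct-7-ene-5-carbaldehyde | O=C[C@]1(C)C[C@@]2(O[Si](C)(C)C(C)(C)C)C=C[C@@H]1C(C)(C)[C@@H]2Cc1cc(OCc3ccccc3)ccc1O[Si](C(C)C)(C(C)C)C(C)C | intermediate
26 | {4-(benzyloxy)-2-[(1-[(tert-butyldimethylsilyl)oxy]-5-ethynyl-3,3,5-trimethylbicyclo[2.2.2]oct-7-en-2-yl)methyl]phenoxy}triisopropylsilane | C#C[C@]1(C)C[C@@]2(O[Si](C)(C)C(C)(C)C)C=C[C@@H]1C(C)(C)[C@@H]2Cc1cc(OCc3ccccc3)ccc1O[Si](C(C)C)(C(C)C)C(C)C | intermediate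
27 | 2-methylcyclohex-2-en-1-one | CC1=CCCCC1=O | starting material
28 | (R)-2-methylcyclohex-2-en-1-ol | CC1=CCCC[C@H]1O | intermediate
29 | (1R,2R,6S)-1-methyl-7-oxabicyclo[4.1.0]heptan-2-ol | C[C@]12O[C@H]1CCC[C@H]2O | intermediate
30 | (1S,6S)-1-methyl-7-oxabicyclo[4.1.0]heptan-2-one | C[C@]12O[C@H]1CCCC2=O | intermediate
31 | 5-iodo-2-methylpent-2-ene | CC(C)=CCCI | starting material
32 | dilithium enolate alkoxide from 30 | [Li+].[Li+].CC1=C([O-])CCC[C@@H]1[O-] | intermediate
33 | (2R,3S)-3-hydroxy-2-methyl-2-(4-methylpent-3-en-1-yl)cyclohexan-1-one | O=C1CCC[C@H](O)[C@@]1(C)CCC=C(C)C | intermediate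
34 | 3-(trifluoroacetoxymercurio) derivative of 35 (C-3 epimers, both converge) | C[C@@]12CCC([Hg]OC(=O)C(F)(F)F)C(C)(C)O[C@H]1CCCC2=O | intermediate
35 | (5aR,9aS)-2,2,5a-trimethyloctahydro-1-benzoxepin-6(2H)-one | C[C@@]12CCCC(C)(C)O[C@H]1CCCC2=O | intermediate
36 | lithium enolate of 35 | [Li+].C[C@@]12CCCC(C)(C)O[C@H]1CCC=C2[O-] | intermediate
37 | (5aR,7S,9aS)-2,2,5a,7-tetramethyloctahydro-1-benzoxepin-6(2H)-one | C[C@H]1CC[C@@H]2OC(C)(C)CCC[C@@]2(C)C1=O | intermediate
38 | 2,2,5a,7-tetramethyl-6-methylidenedecahydro-1-benzoxepine (configuration as in 37) | C[C@H]1CC[C@@H]2OC(C)(C)CCC[C@@]2(C)C1=C | intermediate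
39 | 2,2,5a,7-tetramethyloctahydro-2H-spiro[1-benzoxepine-6,2′-oxirane] (oxygen axial, anti to 5a-methyl) | C[C@H]1CC[C@@H]2OC(C)(C)CCC[C@@]2(C)[C@]13CO3 | intermediate
40 | 2,2,5a,7-tetramethyloctahydro-2H-spiro[1-benzoxepine-6,2′-oxetane] (oxygen on C-6, axial) | C[C@H]1CC[C@@H]2OC(C)(C)CCC[C@@]2(C)[C@]13CCO3 | intermediate
41 | lithium acetylide of 26 | [Li]C#C[C@]1(C)C[C@@]2(O[Si](C)(C)C(C)(C)C)C=C[C@@H]1C(C)(C)[C@@H]2Cc1cc(OCc3ccccc3)ccc1O[Si](C(C)C)(C(C)C)C(C)C | intermediate
42 | 6-(4-{2-[5-(benzyloxy)-2-(triisopropylsilyloxy)benzyl]-1-[(tert-butyldimethylsilyl)oxy]-3,3,5-trimethylbicyclo[2.2.2]oct-7-en-5-yl}but-3-yn-1-yl)-2,2,5a,7-tetramethyldecahydro-1-benzoxepin-6-ol | C[C@H]1CC[C@@H]2OC(C)(C)CCC[C@@]2(C)[C@]1(O)CCC#C[C@]1(C)C[C@@]2(O[Si](C)(C)C(C)(C)C)C=C[C@@H]1C(C)(C)[C@@H]2Cc1cc(OCc3ccccc3)ccc1O[Si](C(C)C)(C(C)C)C(C)C | intermediate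
43 | 6-(4-{2-[5-hydroxy-2-(triisopropylsilyloxy)benzyl]-1-[(tert-butyldimethylsilyl)oxy]-3,3,5-trimethylbicyclo[2.2.2]octan-5-yl}butyl)-2,2,5a,7-tetramethyldecahydro-1-benzoxepin-6-ol | C[C@H]1CC[C@@H]2OC(C)(C)CCC[C@@]2(C)[C@]1(O)CCCC[C@]1(C)C[C@@]2(O[Si](C)(C)C(C)(C)C)CC[C@@H]1C(C)(C)[C@@H]2Cc1cc(O)ccc1O[Si](C(C)C)(C(C)C)C(C)C | intermediate
44 | bis-silyl ether of the target (aryl O-TIPS, bridgehead O-TBS), aryl hydrogen sulfate | C[C@H]1CC[C@@H]2OC(C)(C)CCC[C@@]2(C)[C@]1(O)CCCC[C@]1(C)C[C@@]2(O[Si](C)(C)C(C)(C)C)CC[C@@H]1C(C)(C)[C@@H]2Cc1cc(OS(=O)(=O)O)ccc1O[Si](C(C)C)(C(C)C)C(C)C | intermediate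
45 | CNP0255133.1 | C[C@H]1CC[C@@H]2OC(C)(C)CCC[C@@]2(C)[C@]1(O)CCCC[C@]1(C)C[C@@]2(O)CC[C@@H]1C(C)(C)[C@@H]2Cc1cc(OS(=O)(=O)O)ccc1O | target

## Summary

Total step count: 28. Longest linear sequence: 17 steps (from 4 through steps 3–15 and 25–28 to 45).

Three steps most likely to fail:

Step 6. The hindered α-silyloxy dienolate may add too slowly to the acrylate, so that acrylate oligomerisation takes over, or the second ring-closing Michael addition next to the gem-dimethyl carbon may stall; silyl migration between the two enolate oxygens could also erode regiocontrol. The fallback makes the two C–C bonds in separate operations. Starting from 8, LiN(i-Pr)2 and Me3SiCl would give the trimethylsilyl dienol ether F1. A Lewis acid-promoted Mukaiyama–Michael addition of F1 to methyl acrylate 9 (TiCl4, CH2Cl2, −78 °C), anti to the vinyl group, would give the monocyclic keto ester F2. KOt-Bu in THF would then close the second ring by intramolecular Michael addition, returning to 12.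

Step 19. C-alkylation of the tetrasubstituted enolate by an unactivated primary iodide may be slow, so that proton transfer, O-alkylation or loss of HI from the iodide compete. The fallback introduces the chain with a reactive allylic electrophile and builds the trisubstituted alkene afterwards. Starting from 30, the same Li/NH3 reduction quenched with allyl bromide would give the allyl ketol F3, again anti to the alkoxide. Hydroboration with 9-BBN and perborate oxidation would give the hydroxypropyl ketol F4. Selective TEMPO/PhI(OAc)2 oxidation of the primary alcohol would give the keto aldehyde F5 (in equilibrium with its lactol). Wittig olefination with isopropylidenetriphenylphosphorane would return to 33.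

Step 12. Reduction of the redox-active ester may outpace oxidative addition of the electron-rich, ortho-silyloxy aryl iodide, leading to hydrodecarboxylation or radical dimerisation instead of cross-coupling. The fallback replaces the radical–nickel manifold by a two-electron cross-coupling. Starting from 21, Barton decarboxylative iodination (N-hydroxypyridine-2-thione ester, CHI3, visible light) would give the primary iodide F6. Iodine–lithium exchange with t-BuLi in the presence of 9-methoxy-9-BBN would give the lithium alkylborate F7. B-alkyl Suzuki–Miyaura coupling of F7 with 3 (PdCl2(dppf), K3PO4, DMF) would return to 23.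

Further compounds
F1 | step 6 | tert-butyldimethylsilyl/trimethylsilyl bis-silyl dienol ether of 8 (1-TBSO-2-TMSO-cyclohexa-1,3-diene) | C=C[C@@H]1C(O[Si](C)(C)C(C)(C)C)=C(O[Si](C)(C)C)C=CC1(C)C
F2 | step 6 | methyl 3-{1-[(tert-butyldimethylsilyl)oxy]-5,5-dimethyl-2-oxo-6-vinylcyclohex-3-en-1-yl}propanoate (propanoate anti to vinyl) | COC(=O)CC[C@@]1(O[Si](C)(C)C(C)(C)C)C(=O)C=CC(C)(C)[C@@H]1C=C
F3 | step 19 | (2R,3S)-2-allyl-3-hydroxy-2-methylcyclohexan-1-one | O=C1CCC[C@H](O)[C@@]1(C)CC=C
F4 | step 19 | (2R,3S)-3-hydroxy-2-(3-hydroxypropyl)-2-methylcyclohexan-1-one | O=C1CCC[C@H](O)[C@@]1(C)CCCO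
F5 | step 19 | 3-[(1R,2S)-2-hydroxy-1-methyl-6-oxocyclohexyl]propanal | O=C1CCC[C@H](O)[C@@]1(C)CCC=O
F6 | step 12 | methyl 1-[(tert-butyldimethylsilyl)oxy]-2-(iodomethyl)-3,3,5-trimethylbicyclo[2.2.2]oct-7-ene-5-carboxylate | COC(=O)[C@]1(C)C[C@@]2(O[Si](C)(C)C(C)(C)C)C=C[C@@H]1C(C)(C)[C@@H]2CI
F7 | step 12 | lithium B-alkyl-B-methoxy-9-borabicyclo[3.3.1]nonane ate complex from F6 | [Li+].COC(=O)[C@]1(C)C[C@@]2(O[Si](C)(C)C(C)(C)C)C=C[C@@H]1C(C)(C)[C@@H]2C[B-]1(OC)C3CCCC1CCC3
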